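A direct plan would build the diquinane first: Pauson–Khand cyclisation, reduction and elimination would give the ring-fused cyclopentadiene A1, and a Rh2(S-DOSP)4 vinylcarbenoid (4+3) annulation with the vinyldiazoacetate A2 would close ring C as the tricyclic diene ester A3. A formaldehyde ene reaction would give the C6-quaternary alcohol A4, and C2 homologation and SeO2 oxidation the C10 allylic alcohol A5. Its weakest steps would be the (4+3) annulation (A1 shifts hydrogen and dimerises; site, face and both bridgeheads would rest on the catalyst alone), the Me2AlCl ene reaction that creates C6 (regio- and facial control unsecured) and the SeO2 hydroxylation of neopentyl C10 beside an electron-poor enoate (no handle for stereocontrol).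

The route rests on a dearomative (5+2) disconnection of C1–C5 and C6–C7: ring C (C1, C10, C9, C8, C7, C11) is a masked 3-hydroxy-4-alkylbenzoate in which C11 is the phenol carbon, C8 carries the carboxyl and C1 the side chain ending in a trisubstituted allene. One oxidation would close rings A and B, set C1, C6, C7 and C10 from the benzylic centre C2 and the allene axis, install the C10 oxygen and the C8=C9 enoate, and leave C4=C5 for the hydrogenation that sets the trans A/B fusion. No labile cyclopentadiene, no ene reaction and no allylic C–H oxidation remain; C2 carries its acetal from the start.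

Key step: step 10

Numbering used throughout, also for open-chain precursors: tricyclo[5.3.1.0(1,5)]undecane, C1 spiro bridgehead, C2 (CHO), C6 (Me, CH2OH), C8 (CO2H), C10 (O-acyl), C11 one-carbon bridge; ring A = C1–C5, ring B = C1, C5, C6, C7, C11. TBS = tert-butyldimethylsilyl, TES = triethylsilyl.
Remark: the SMILES puts H-5 on the face of C11, so rings A and B are trans-fused (a direct closure of ring A onto ring B could only give the cis fusion); the route is planned for this configuration.

Step 1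
Reactants: 1 3-hydroxy-4-iodobenzoic acid
Product: 2 tert-butyl 3-hydroxy-4-iodobenzoate
Conditions: Me2NCH(OtBu)2, toluene, 80 °C
Reagents that add atoms: N,N-dimethylformamide di-tert-butyl acetal (CN(C)C(OC(C)(C)C)OC(C)(C)C)
Why: Esterification of the carboxylic acid with the amide acetal should leave the phenol free; no stereocentre is involved.

Step 2
Reactants: 2 tert-butyl 3-hydroxy-4-iodobenzoate
Product: 3 tert-butyl 3-hydroxy-4-(4,4,5,5-tetramethyl-1,3,2-dioxaborolan-2-yl)benzoate
Conditions: B2pin2, Pd(dppf)Cl2 (3 mol %), KOAc, 1,4-dioxane, 85 °C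
Reagents that add atoms: bis(pinacolato)diboron (CC1(C)OB(OC1(C)C)B1OC(C)(C)C(C)(C)O1)
Why: Miyaura borylation of the aryl iodide, which tolerates the free ortho hydroxyl and the tert-butyl ester.

Step 3
Reactants: 4 2,2-dimethoxyacetaldehyde
Product: 5 (2E)-N,4,4-trimethoxy-N-methylbut-2-enamide
Conditions: Ph3P=CHC(O)N(OMe)Me, CH2Cl2/H2O, rt
Reagents that add atoms: N-methoxy-N-methyl-2-(triphenyl-λ5-phosphanylidene)acetamide (CON(C)C(=O)C=P(c1ccccc1)(c1ccccc1)c1ccccc1)
Why: Wittig olefination with a stabilised ylide should give the E enamide, which carries the future C2 aldehyde as its acetal and C4 as a Weinreb amide.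

Step 4
Reactants: 3 tert-butyl 3-hydroxy-4-(4,4,5,5-tetramethyl-1,3,2-dioxaborolan-2-yl)benzoate; 5 (2E)-N,4,4-trimethoxy-N-methylbut-2-enamide
Product: 6 tert-butyl 4-[(2S)-1,1-dimethoxy-4-[methoxy(methyl)amino]-4-oxobutan-2-yl]-3-hydroxybenzoate
Conditions: Rh(acac)(C2H4)2 (3 mol %), (R)-BINAP, K2CO3 (0.5 equiv), 1,4-dioxane/H2O 10:1, 90 °C
Reagents that add atoms: none
Why: Hayashi–Miyaura rhodium-catalysed asymmetric 1,4-addition, in which (R)-BINAP is chosen because the quadrant model predicts aryl delivery to the Re face of C3 of the E enamide, which sets the benzylic centre C2 as S.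

Step 5
Reactants: 6 tert-butyl 4-[(2S)-1,1-dimethoxy-4-[methoxy(methyl)amino]-4-oxobutan-2-yl]-3-hydroxybenzoate
Product: 7 tert-butyl 3-[(tert-butyldimethylsilyl)oxy]-4-[(2S)-1,1-dimethoxy-4-[methoxy(methyl)amino]-4-oxobutan-2-yl]benzoate
Conditions: TBSCl, imidazole, DMF, rt
Reagents that add atoms: tert-butyldimethylsilyl chloride (CC(C)(C)[Si](C)(C)Cl)
Why: Silyl ether formation masks the phenol so that it is neither deprotonated nor mesylated in the next three steps; C2 is not touched.

Step 6
Reactants: 7 aryl silyl ether Weinreb amide; 8 tert-butyldimethyl(prop-2-yn-1-yloxy)silane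
Product: 10 tert-butyl 3-[(tert-butyldimethylsilyl)oxy]-4-[(2S)-7-[(tert-butyldimethylsilyl)oxy]-1,1-dimethoxy-4-oxohept-5-yn-2-yl]benzoate, via lithium acetylide 9 (not isolated)
Conditions: 8, n-BuLi, THF, −78 °C; then 7, −78 → 0 °C; aq. NH4Cl
Reagents that add atoms: none
Why: Weinreb ketone synthesis, in which the chelated tetrahedral adduct stops at mono-addition and gives the ynone; C2 is β to the carbonyl and is not affected.

Step 7
Reactants: 10 ynone
Product: 11 tert-butyl 3-[(tert-butyldimethylsilyl)oxy]-4-[(2S,4S)-7-[(tert-butyldimethylsilyl)oxy]-4-hydroxy-1,1-dimethoxyhept-5-yn-2-yl]benzoate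
Conditions: Ru[(S,S)-TsDPEN](p-cymene) (2 mol %), i-PrOH, rt
Reagents that add atoms: none
Why: Noyori asymmetric transfer hydrogenation of the ynone, in which the (S,S) catalyst places the alkynyl group in the π site and should set C4 as S under catalyst control.

Step 8
Reactants: 11 (2S,4S)-propargylic alcohol
Product: 13 tert-butyl 3-[(tert-butyldimethylsilyl)oxy]-4-[(2S)-7-[(tert-butyldimethylsilyl)oxy]-1,1-dimethoxy-6-methylhepta-4,5-dien-2-yl]benzoate with allene axis P (aS), via propargylic mesylate 12 (not isolated)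
Conditions: MsCl, Et3N, CH2Cl2, −40 °C; aqueous work-up; then MeMgBr (3 equiv), CuBr (10 mol %), LiBr, THF, −78 → −30 °C
Reagents that add atoms: methylmagnesium bromide (C[Mg]Br)
Why: Copper-catalysed anti-SN2′ substitution of the propargylic mesylate by the methyl Grignard reagent at C6 transfers the C4 centre (S) into the allene axis (P), the mesylate being a far better leaving group than the silyl ether on the other propargylic carbon.

Step 9
Reactants: 13 allene with aryl silyl ether
Product: 14 tert-butyl 4-[(2S)-7-[(tert-butyldimethylsilyl)oxy]-1,1-dimethoxy-6-methylhepta-4,5-dien-2-yl]-3-hydroxybenzoate with allene axis P (aS)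
Conditions: K2CO3 (0.3 equiv), MeOH, 0 °C → rt
Reagents that add atoms: none
Why: Base-catalysed methanolysis should cleave only the aryl silyl ether (phenoxide leaving group), while the alkyl silyl ether, acetal, tert-butyl ester and allene remain.

Step 10
Reactants: 14 allenyl phenol
Product: 16 tert-butyl 10-acetoxy-6-{[(tert-butyldimethylsilyl)oxy]methyl}-2-(dimethoxymethyl)-6-methyl-11-oxotricyclo[5.3.1.0(1,5)]undeca-4,8-diene-8-carboxylate (C1 and C7 as in the target; CH2OTBS and OAc syn to C11; CH(OMe)2 cis to C10), via aryloxy(acetoxy)phenyl-λ3-iodane 15 (not isolated)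
Conditions: PhI(OAc)2 (1.1 equiv), (CF3)2CHOH/CH2Cl2 1:3, −40 → 0 °C
Reagents that add atoms: (diacetoxyiodo)benzene (CC(=O)OI(OC(C)=O)c1ccccc1)
Why: Proposed new method: ligand exchange gives the aryl-λ3-iodane 15, whose ionisation (loss of PhI) leaves a phenoxonium ion, that is the pentadienyl cation C1–C10–C9–C8–C7 bridged by the C11 carbonyl; the central allene carbon C5 attacks C1 through the C5=C6 π bond, the incipient tertiary cation at C6 bonds to C7 in a concerted, asynchronous (5+2) cycloaddition, and the remaining allyl cation C8–C9–C10 is captured by acetate. The closest known reaction type is the oxidative-dearomatisation-induced intramolecular (5+2) cycloaddition of ortho-(alkenylalkyl)phenols with trisubstituted alkenes, extended here to an allene as the 2π partner (allenes are known 2π partners in oxidopyrylium (5+2) cycloadditions). Ring A closes in 5-exo mode with respect to the reacting C5=C6 bond at the ipso carbon C1 (spiro centre), and ring B closes by the C6–C7 bond, which completes the bicyclo[3.2.1]octenone, while the orthogonal C4=C5 bond of the allene stays in ring A. C1 and C7 are set by the C2 stereocentre (1,3-allylic strain keeps C2–H next to the C11 oxygen and the acetal next to C10–H, so the tether can reach one arene face only), C6 by the allene axis (suprafacial use of C5=C6 places CH2OTBS on the face of C11), and C10 by acetate approach anti to the C5–C6 bridge. The step needs ring closure at C6 to outrun rotation of the C6 cation into conjugation with C4=C5, which the pre-organised geometry (the C6 lobe points at C7 while C5–C1 forms) and the non-nucleophilic ionising solvent should secure. Acetate capture at C10 and not at C8 is secured by the C8 ester, which leaves C10 as the only terminus that gives the conjugated enoate.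

Step 11
Reactants: 16 tricyclic 11-ketone
Product: 17 11-(4-methylbenzenesulfonyl)hydrazone of 16
Conditions: TsNHNH2, MeOH, 50 °C
Reagents that add atoms: p-toluenesulfonohydrazide (Cc1ccc(cc1)S(=O)(=O)NN)
Why: Hydrazone condensation at the strained bridging C11 ketone, the only carbonyl that can condense (the aldehyde is an acetal, the others are esters).

Step 12
Reactants: 17 tosylhydrazone
Product: 19 tert-butyl 10-acetoxy-6-{[(tert-butyldimethylsilyl)oxy]methyl}-2-(dimethoxymethyl)-6-methyltricyclo[5.3.1.0(1,5)]undeca-4,8-diene-8-carboxylate, via monoalkyldiazene 18 (not isolated)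
Conditions: catecholborane, CHCl3, 0 °C; then NaOAc·3H2O, reflux
Reagents that add atoms: none
Why: Kabalka-type tosylhydrazone reduction (B–H addition to C=N, acetate-induced loss of sulfinate, then loss of N2 from the diazene) should turn C11 into CH2 while the enoate, the allylic acetate and both alkenes are inert to catecholborane at 0 °C.

Step 13
Reactants: 19 silyl ether
Product: 20 tert-butyl 10-acetoxy-2-(dimethoxymethyl)-6-(hydroxymethyl)-6-methyltricyclo[5.3.1.0(1,5)]undeca-4,8-diene-8-carboxylate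
Conditions: HF·pyridine, pyridine, THF, 0 °C → rt
Reagents that add atoms: none
Why: Fluoride cleavage of the only silyl ether under pyridine buffering, which should spare the acetal, the acetate and the tert-butyl ester.

Step 14
Reactants: 20 homoallylic alcohol
Product: 21 tert-butyl 10-acetoxy-2-(dimethoxymethyl)-6-(hydroxymethyl)-6-methyltricyclo[5.3.1.0(1,5)]undec-8-ene-8-carboxylate (H-5 syn to C11 and cis to CH2OH)
Conditions: [Ir(cod)(PCy3)(py)]PF6 (5 mol %), H2 (1 atm), CH2Cl2, rt
Reagents that add atoms: none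
Why: Hydroxyl-directed homogeneous hydrogenation, in which the cationic iridium complex [Ir(cod)(PCy3)(py)]PF6 bound to the C6 CH2OH delivers H2 to C4=C5 from the face of C11 and so sets H-5 (trans A/B fusion) under kinetic control, while the electron-poor C8=C9 enoate, which has no free hydroxyl nearby, should be left.

Step 15
Reactants: 21 primary alcohol
Product: 22 triethylsilyl ether of 21
Conditions: Et3SiCl, imidazole, CH2Cl2, 0 °C
Reagents that add atoms: triethylsilyl chloride (CC[Si](CC)(CC)Cl)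
Why: Silyl ether formation at the only free hydroxyl; no stereocentre is touched.

Step 16
Reactants: 22 acetate
Product: 23 tert-butyl 2-(dimethoxymethyl)-10-hydroxy-6-methyl-6-{[(triethylsilyl)oxy]methyl}tricyclo[5.3.1.0(1,5)]undec-8-ene-8-carboxylate (10-OH syn to C11)
Conditions: K2CO3, MeOH, rt
Reagents that add atoms: none
Why: Base-catalysed transesterification with methanol removes the acetate with retention at C10, while the hindered tert-butyl enoate and the neopentyl silyl ether should survive.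

Step 17
Reactants: 24 dec-9-ynoic acid; 25 (6-bromohexyloxy)(tert-butyl)dimethylsilane
Product: 27 16-[(tert-butyldimethylsilyl)oxy]hexadec-9-ynoic acid, via dilithium acetylide carboxylate 26 (not isolated)
Conditions: n-BuLi (2.1 equiv), THF/HMPA, −78 → 0 °C; then 25, 0 °C → rt; aq. HCl
Reagents that add atoms: none
Why: Alkylation of the acetylide–carboxylate dianion with the primary bromide occurs at carbon only and gives the C16 chain.

Step 18
Reactants: 27 alkynoic acid
Product: 28 (9Z)-16-[(tert-butyldimethylsilyl)oxy]hexadec-9-enoic acid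
Conditions: H2 (1 atm), Pd/CaCO3 poisoned with Pb (Lindlar), quinoline, EtOAc, rt
Reagents that add atoms: none
Why: Lindlar semihydrogenation adds H2 syn and stops at the alkene, which sets the 9Z geometry.

Step 19
Reactants: 23 C10 alcohol; 28 (9Z)-16-[(tert-butyldimethylsilyl)oxy]hexadec-9-enoic acid
Product: 30 tert-butyl 2-(dimethoxymethyl)-6-methyl-10-{[(9Z)-16-[(tert-butyldimethylsilyl)oxy]hexadec-9-enoyl]oxy}-6-{[(triethylsilyl)oxy]methyl}tricyclo[5.3.1.0(1,5)]undec-8-ene-8-carboxylate, via mixed anhydride 29 (not isolated)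
Conditions: 2,4,6-Cl3C6H2COCl, Et3N, THF, rt; then 23, DMAP, toluene, 40 °C
Reagents that add atoms: none
Why: Yamaguchi esterification acylates the hindered C10 hydroxyl at oxygen with retention, and C2 cannot epimerise because the aldehyde is still an acetal.

Step 20
Reactants: 30 fully protected ester
Product: 31 target, (1R,2S,5S,6S,7S,10S)-2-formyl-6-(hydroxymethyl)-10-{[(9Z)-16-hydroxyhexadec-9-enoyl]oxy}-6-methyltricyclo[5.3.1.0(1,5)]undec-8-ene-8-carboxylic acid
Conditions: TFA/CH2Cl2/H2O 10:10:1, 0 °C → rt; then NaHCO3, MeOH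
Reagents that add atoms: water (O)
Why: Global acidolysis (acetal hydrolysis, cleavage of both silyl ethers, loss of isobutene from the tert-butyl ester) works without strong base, so C2–H next to the aldehyde is not touched, and the C10 ester should not ionise because its allyl cation would be destabilised by the C8 carboxyl.

**Compound list**
1 | 3-hydroxy-4-iodobenzoic acid | OC(=O)c1ccc(I)c(O)c1 | starting material
2 | tert-butyl 3-hydroxy-4-iodobenzoate | CC(C)(C)OC(=O)c1ccc(I)c(O)c1 | intermediate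
3 | tert-butyl 3-hydroxy-4-(4,4,5,5-tetramethyl-1,3,2-dioxaborolan-2-yl)benzoate | CC(C)(C)OC(=O)c1ccc(B2OC(C)(C)C(C)(C)O2)c(O)c1 | intermediate
4 | 2,2-dimethoxyacetaldehyde | COC(OC)C=O | starting material
5 | (2E)-N,4,4-trimethoxy-N-methylbut-2-enamide | COC(OC)/C=C/C(=O)N(C)OC | intermediate
6 | tert-butyl 4-[(2S)-1,1-dimethoxy-4-[methoxy(methyl)amino]-4-oxobutan-2-yl]-3-hydroxybenzoate | COC(OC)[C@@H](CC(=O)N(C)OC)c1ccc(cc1O)C(=O)OC(C)(C)C | intermediate
7 | tert-butyl 3-[(tert-butyldimethylsilyl)oxy]-4-[(2S)-1,1-dimethoxy-4-[methoxy(methyl)amino]-4-oxobutan-2-yl]benzoate | COC(OC)[C@@H](CC(=O)N(C)OC)c1ccc(cc1O[Si](C)(C)C(C)(C)C)C(=O)OC(C)(C)C | intermediate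
8 | tert-butyldimethyl(prop-2-yn-1-yloxy)silane | C#CCO[Si](C)(C)C(C)(C)C | starting material
9 | lithium acetylide of 8 | [Li]C#CCO[Si](C)(C)C(C)(C)C | intermediate
10 | tert-butyl 3-[(tert-butyldimethylsilyl)oxy]-4-[(2S)-7-[(tert-butyldimethylsilyl)oxy]-1,1-dimethoxy-4-oxohept-5-yn-2-yl]benzoate | COC(OC)[C@@H](CC(=O)C#CCO[Si](C)(C)C(C)(C)C)c1ccc(cc1O[Si](C)(C)C(C)(C)C)C(=O)OC(C)(C)C | intermediate
11 | tert-butyl 3-[(tert-butyldimethylsilyl)oxy]-4-[(2S,4S)-7-[(tert-butyldimethylsilyl)oxy]-4-hydroxy-1,1-dimethoxyhept-5-yn-2-yl]benzoate | COC(OC)[C@@H](C[C@H](O)C#CCO[Si](C)(C)C(C)(C)C)c1ccc(cc1O[Si](C)(C)C(C)(C)C)C(=O)OC(C)(C)C | intermediate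
12 | methanesulfonate of 11 (4S) | COC(OC)[C@@H](C[C@H](OS(C)(=O)=O)C#CCO[Si](C)(C)C(C)(C)C)c1ccc(cc1O[Si](C)(C)C(C)(C)C)C(=O)OC(C)(C)C | intermediate
13 | tert-butyl 3-[(tert-butyldimethylsilyl)oxy]-4-[(2S)-7-[(tert-butyldimethylsilyl)oxy]-1,1-dimethoxy-6-methylhepta-4,5-dien-2-yl]benzoate, allene axis P (aS) | COC(OC)[C@@H](CC=[C@@]=C(C)CO[Si](C)(C)C(C)(C)C)c1ccc(cc1O[Si](C)(C)C(C)(C)C)C(=O)OC(C)(C)C | intermediate
14 | tert-butyl 4-[(2S)-7-[(tert-butyldimethylsilyl)oxy]-1,1-dimethoxy-6-methylhepta-4,5-dien-2-yl]-3-hydroxybenzoate, allene axis P (aS) | COC(OC)[C@@H](CC=[C@@]=C(C)CO[Si](C)(C)C(C)(C)C)c1ccc(cc1O)C(=O)OC(C)(C)C | intermediate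
15 | aryloxy(acetoxy)phenyl-λ3-iodane of 14 | COC(OC)[C@@H](CC=[C@@]=C(C)CO[Si](C)(C)C(C)(C)C)c1ccc(cc1OI(OC(C)=O)c2ccccc2)C(=O)OC(C)(C)C | intermediate
16 | tert-butyl 10-acetoxy-6-{[(tert-butyldimethylsilyl)oxy]methyl}-2-(dimethoxymethyl)-6-methyl-11-oxotricyclo[5.3.1.0(1,5)]undeca-4,8-diene-8-carboxylate; CH2OTBS and OAc syn to C11, CH(OMe)2 cis to C10 | C[C@@]1(CO[Si](C)(C)C(C)(C)C)[C@@H]2C(=O)[C@]3([C@@H](OC(C)=O)C=C2C(=O)OC(C)(C)C)[C@@H](C(OC)OC)CC=C13 | intermediate
17 | 11-(4-methylbenzenesulfonyl)hydrazone of 16 | C[C@@]1(CO[Si](C)(C)C(C)(C)C)[C@@H]2C(=NNS(=O)(=O)c4ccc(C)cc4)[C@]3([C@@H](OC(C)=O)C=C2C(=O)OC(C)(C)C)[C@@H](C(OC)OC)CC=C13 | intermediate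
18 | 11-diazenyl compound (monoalkyldiazene) | C[C@@]1(CO[Si](C)(C)C(C)(C)C)[C@@H]2C(N=N)[C@]3([C@@H](OC(C)=O)C=C2C(=O)OC(C)(C)C)[C@@H](C(OC)OC)CC=C13 | intermediate
19 | tert-butyl 10-acetoxy-6-{[(tert-butyldimethylsilyl)oxy]methyl}-2-(dimethoxymethyl)-6-methyltricyclo[5.3.1.0(1,5)]undeca-4,8-diene-8-carboxylate | C[C@@]1(CO[Si](C)(C)C(C)(C)C)[C@@H]2C[C@]3([C@@H](OC(C)=O)C=C2C(=O)OC(C)(C)C)[C@@H](C(OC)OC)CC=C13 | intermediate
20 | tert-butyl 10-acetoxy-2-(dimethoxymethyl)-6-(hydroxymethyl)-6-methyltricyclo[5.3.1.0(1,5)]undeca-4,8-diene-8-carboxylate | C[C@@]1(CO)[C@@H]2C[C@]3([C@@H](OC(C)=O)C=C2C(=O)OC(C)(C)C)[C@@H](C(OC)OC)CC=C13 | intermediate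
21 | tert-butyl 10-acetoxy-2-(dimethoxymethyl)-6-(hydroxymethyl)-6-methyltricyclo[5.3.1.0(1,5)]undec-8-ene-8-carboxylate, H-5 syn to C11 | C[C@@]1(CO)[C@@H]2C[C@]3([C@@H](OC(C)=O)C=C2C(=O)OC(C)(C)C)[C@@H](C(OC)OC)CC[C@@H]13 | intermediate
22 | triethylsilyl ether of 21 | C[C@@]1(CO[Si](CC)(CC)CC)[C@@H]2C[C@]3([C@@H](OC(C)=O)C=C2C(=O)OC(C)(C)C)[C@@H](C(OC)OC)CC[C@@H]13 | intermediate
23 | tert-butyl 2-(dimethoxymethyl)-10-hydroxy-6-methyl-6-{[(triethylsilyl)oxy]methyl}tricyclo[5.3.1.0(1,5)]undec-8-ene-8-carboxylate | C[C@@]1(CO[Si](CC)(CC)CC)[C@@H]2C[C@]3([C@@H](O)C=C2C(=O)OC(C)(C)C)[C@@H](C(OC)OC)CC[C@@H]13 | intermediate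
24 | dec-9-ynoic acid | C#CCCCCCCCC(=O)O | starting material
25 | (6-bromohexyloxy)(tert-butyl)dimethylsilane | CC(C)(C)[Si](C)(C)OCCCCCCBr | starting material
26 | dilithium salt of dec-9-ynoic acid (carboxylate and acetylide) | [Li+].[Li+].[O-]C(=O)CCCCCCCC#[C-] | intermediate
27 | 16-[(tert-butyldimethylsilyl)oxy]hexadec-9-ynoic acid | CC(C)(C)[Si](C)(C)OCCCCCCC#CCCCCCCCC(=O)O | intermediate
28 | (9Z)-16-[(tert-butyldimethylsilyl)oxy]hexadec-9-enoic acid | CC(C)(C)[Si](C)(C)OCCCCCC/C=C\CCCCCCCC(=O)O | intermediate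
29 | mixed anhydride of 28 with 2,4,6-trichlorobenzoic acid | CC(C)(C)[Si](C)(C)OCCCCCC/C=C\CCCCCCCC(=O)OC(=O)c1c(Cl)cc(Cl)cc1Cl | intermediate
30 | fully protected ester (tert-butyl ester, TES ether, TBS ether, dimethyl acetal) | C[C@@]1(CO[Si](CC)(CC)CC)[C@@H]2C[C@]3([C@@H](OC(=O)CCCCCCC/C=C\CCCCCCO[Si](C)(C)C(C)(C)C)C=C2C(=O)OC(C)(C)C)[C@@H](C(OC)OC)CC[C@@H]13 | intermediate
31 | target CNP0148862.1 | C[C@@]1(CO)[C@@H]2C[C@]3([C@@H](OC(=O)CCCCCCC/C=C\CCCCCCO)C=C2C(=O)O)[C@@H](C=O)CC[C@@H]13 | target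

Total step count: 20. Longest linear sequence: 17 steps (steps 1, 2, 4–16, 19, 20).

**Steps most likely to fail**

Step 10 (allene (5+2) cascade). The C6 cation could rotate into the C4–C6 allyl cation and be trapped by acetate before ring B closes, or the ester-bearing dienone could be too poor a partner for the second bond.

Step 14 (directed hydrogenation to the strained trans fusion). Poor facial selectivity or competing reduction of the C8=C9 enoate could occur.

Step 12 (C11 deoxygenation). Hydride addition to the hindered C=N could be incomplete, or the diazene could fragment in another way. The fallback sets out from 16 and uses radical deoxygenation of the derived alcohol. NaBH4 in MeOH at −20 °C would give the 11-alcohol F1, and 1,1'-thiocarbonyldiimidazole with DMAP the 11-O-(imidazol-1-ylthiocarbonyl) derivative F2. Bu3SnH and AIBN in toluene at 90 °C (Barton–McCombie) would give 19, where the route is rejoined.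

**Further compounds**
F1 | step 12 | 11-alcohol from 16 (C11 configuration of no consequence) | C[C@@]1(CO[Si](C)(C)C(C)(C)C)[C@@H]2C(O)[C@]3([C@@H](OC(C)=O)C=C2C(=O)OC(C)(C)C)[C@@H](C(OC)OC)CC=C13
F2 | step 12 | 11-O-(imidazol-1-ylthiocarbonyl) derivative of F1 | C[C@@]1(CO[Si](C)(C)C(C)(C)C)[C@@H]2C(OC(=S)n4ccnc4)[C@]3([C@@H](OC(C)=O)C=C2C(=O)OC(C)(C)C)[C@@H](C(OC)OC)CC=C13
A1 | direct plan | 4'-methyl-3',6'-dihydro-2'H-spiro[1,3-dioxolane-2,1'-pentalene] | CC1=CCC2=C1CCC23OCCO3
A2 | direct plan | tert-butyl 2-diazobut-3-enoate | C=CC(=[N+]=[N-])C(=O)OC(C)(C)C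
A3 | direct plan | tert-butyl 2,2-(ethylenedioxy)-6-methyltricyclo[5.3.1.0(1,5)]undeca-5,8-diene-8-carboxylate | CC=1[C@@H]2C[C@]3(CC=C2C(=O)OC(C)(C)C)C4(OCCO4)CCC=13
A4 | direct plan | tert-butyl 2,2-(ethylenedioxy)-6-(hydroxymethyl)-6-methyltricyclo[5.3.1.0(1,5)]undeca-4,8-diene-8-carboxylate | C[C@@]1(CO)[C@@H]2C[C@]3(CC=C2C(=O)OC(C)(C)C)C4(OCCO4)CC=C13
A5 | direct plan | tert-butyl 6-{[(tert-butyldimethylsilyl)oxy]methyl}-2-(dimethoxymethyl)-10-hydroxy-6-methyltricyclo[5.3.1.0(1,5)]undec-8-ene-8-carboxylate | C[C@@]1(CO[Si](C)(C)C(C)(C)C)[C@@H]2C[C@]3([C@@H](O)C=C2C(=O)OC(C)(C)C)[C@@H](C(OC)OC)CC[C@@H]13
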